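Compound numbers are those of the steps and of the compound list. Ring letters: A is the benzo ring of the chromenone, C the pyranone, B the pendant aryl ring, D the dimethylpyran ring fused to ring B.

## Analysis of the target

Target 19 is an isoflavone. Benzo ring A and pyranone ring C form the chromen-4-one, and C3 carries aryl ring B, which is also the benzo ring of a 2,2-dimethyl-2H-chromene (pyran ring D). Ring A has one free hydroxyl at C7, para to C4a. Going round ring B from the carbon bonded to C3 (chromene C6), it carries the free 2'-hydroxyl (chromene C5), the vinylic carbon of ring D (at C4a), the ring D oxygen (at C8a), a methoxy group (C8) and one hydrogen (C7). There is no stereocentre, so the problem is one of connectivity and of keeping four oxygens apart. The sensitive groups are three: the styrene-type double bond of ring D (acid, electrophiles, hydrogenation, ultraviolet light); the 2'-hydroxyl, which is para to the methoxy group and so a hydroquinone monoether that oxidants turn into a quinone; and the pyranone, which strong nucleophiles open at C2. The difficulty is to join two electron-rich, differently oxygenated arenes through C2, C3 and C4 without touching ring D or scrambling the ring B oxygens. The route rests on the fact that C4 is a lone carbonyl carbon bonded only to C4a of ring A and to C3, while C3 bears ring B and C2 is a CH next to O1. C4 can therefore come from carbon monoxide, placed between an aryl iodide carbon (C4a) and a vinyl–boron carbon (C3) that already holds ring B and the future C2 as its methylene.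

## Retrosynthetic reasoning

**19 from 18.** The last bond cut is the acetal C–O bond of a methoxymethyl ether on the 2'-oxygen. It is removed last because the free 2'-phenol, para to methoxy, would not survive the oxidation that precedes it. Dilute acid at moderate temperature is enough, which ring D tolerates.

**18 from 17.** The C2=C3 double bond is taken back to the saturated isoflavanone 17. This is the oxidation level that a conjugate addition onto a terminal methylene delivers. The C3 stereocentre of 17 is of no concern because it becomes planar again. The forward step must remove two hydrogens from an activated α-aryl ketone position without touching ring D or ring B.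

**17 from 13, 14 and 11.** O1–C2 is cut first (retro-oxa-Michael), giving the open dihydroxy enone 16 and its diacetate 15. Then C4a–C4 and C4–C3 are cut on either side of the carbonyl carbon. This leaves aryl iodide 13, carbon monoxide 14 and vinyl boronate 11. The cut is made here because C4 has no other substituent, so both bonds can be formed in one catalytic cycle from three simple pieces. A cut at C3–C1' would instead need a preformed ring C and a ring B aryl metal. The forward step has to take up 14 before transmetalation, and then close ring C through the ring A oxygen only.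

**13 from 12.** Two O-acyl bonds are cut. The acetates keep the ring A phenols from capturing the acylpalladium intermediate. They are cleaved by the same basic alcoholysis that triggers ring closure, so they cost one step and no separate deprotection.

**11 from 10, and 10 from 9.** The C–B bond comes from a C–O triflate bond, and that from the enolate of methyl ketone 9. The acetyl carbonyl carbon becomes C3 and the acetyl methyl becomes C2. The acetyl group that steers the ring B chemistry thus ends up as two of the three carbons of the linking unit.

**9 from 8.** The methoxymethyl ether is placed on the chelated 5-hydroxyl once ring D is in place. It is base-stable, small enough for a flanked phenol and acid-cleavable under mild conditions.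

**8 from 6, and 6 from 4 and 5.** Ring D is opened at its aryl–vinyl bond and its O–C(CH3)2 bond, going back through allenylphenol 7 to aryl propargyl ether 6 and on to phenol 4 and chloroalkyne 5. The regiochemistry is fixed by structure. In 6 one ortho position of the ether oxygen carries the methoxy group, so the sigmatropic shift can only end at the carbon between the two oxygens. The chelated 2-hydroxyl of 4 leaves the 4-hydroxyl as the one that is alkylated.

**4 from 3, and 3 from 1.** The aryl–acetyl bond is cut (C-acetylation para to one hydroxyl and ortho to the other). The second hydroxyl of 3 is traced back to the aldehyde carbon of 1 through formate 2, by oxidative excision of that carbon. The methoxy group of 1 is carried unchanged to C8 of ring D in 19, so the ring B oxygens are differentiated from the start.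

## Alternatives that were turned down

**Alternative 1:**
- Disconnection: C3–C4 and O1–C2 of ring C. Ring A arrives as benzodioxinone A2 (7-(methoxymethoxy)-2,2-dimethyl-4H-1,3-benzodioxin-4-one). Ring B arrives as enamine A3 (the morpholine enamine of the ring B arylacetaldehyde, with ring D saturated).
- Forward key step: light near 300 nm makes A2 lose the ketone of its ketal and form a quinoketene. The β-carbon of A3 attacks the ketene carbon, the ring A oxygen closes onto the iminium carbon, and loss of the amine gives isoflavone A1 (3-[8-methoxy-5-(methoxymethoxy)-2,2-dimethylchroman-6-yl]-7-(methoxymethoxy)-4H-chromen-4-one).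
- For: the ring closure is neutral, needs no reagent and no metal, and gives ring C directly at the isoflavone oxidation level. On this point it is stronger than the chosen route, which needs step 10.
- Against: 2H-chromenes are photochromic, and the same light would open ring D to a quinone methide. Ring D must therefore be carried saturated (A1 is a chroman) and dehydrogenated late at an unactivated CH2–CH2 unit. The liberated amine can trap the ketene as an amide. A3 needs a one-carbon homologation of a ring B aldehyde and is prone to hydrolysis. Two acetal groups remain to be removed.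
- Comparison: both routes need one dehydrogenation. The chosen route places it at the activated α-aryl ketone position of 17, has ring D in its final form from step 4, and runs thermally.

**Alternative 2:**
- Disconnection: C4–C4a only. The precursor is lactone A5, in which the ring B arylacetic acid is closed onto its own 2'-oxygen and the α-carbon carries a (3-hydroxyphenoxy)methylidene group that already contains O1, C2 and the C2=C3 double bond.
- Forward key step: a superacid activates the lactone carbonyl, the resorcinol ring attacks it (Friedel–Crafts acylation, C4–C4a), ring C closes and the lactone opens to free the 2'-hydroxyl. The product is A4 (7-hydroxy-3-(5-hydroxy-8-methoxy-2,2-dimethylchroman-6-yl)-4H-chromen-4-one).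
- For: no protecting group is needed, since the lactone masks the 2'-oxygen and the key step releases it, and the isoflavone level is reached directly. In protecting-group economy it is stronger than the chosen route.
- Against: the superacid is incompatible with the ring D double bond, so A4 is again a chroman. The late ring D dehydrogenation would have to be run on a free 2'-hydroxyl para to methoxy, which a quinone oxidant attacks first, so protection would come back. Ring A can be acylated on either side of the ether oxygen (para to the free hydroxyl, as wanted, or between the two oxygens), and only a steric and electronic preference decides. The enol ether is acid-labile.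
- Comparison: the chosen route fixes the C4–C4a bond site by the iodine atom and never exposes ring D to strong acid. It pays for this with three protecting-group operations (steps 5, 8 and 11).

**Alternative 3:**
- Disconnection: C3–C1' and O1–C2. The components are enaminone A7 ((E)-3-(dimethylamino)-1-[2-hydroxy-4-(methoxymethoxy)phenyl]prop-2-en-1-one) and quinone A8 (2,2-dimethyl-2H-chromene-5,8-dione).
- Forward key step: the α-carbon of A7 adds to C6 of A8, the adduct tautomerises to the hydroquinone, and the ring A phenol displaces the amine to close ring C. The product is A6 (3-(5,8-dihydroxy-2,2-dimethyl-2H-chromen-6-yl)-7-(methoxymethoxy)-4H-chromen-4-one).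
- For: it is the most convergent plan. Ring B comes from a simple quinone, no metal is used, ring D is already unsaturated and the isoflavone level is reached directly. In step count it is probably stronger than the chosen route.
- Against: A6 has two free hydroxyls on ring B (C5 and C8) and only the C8 one may be methylated, which rests on a steric difference and not on structure. Addition at C6 and not at C7 of A8 depends only on the polarisation by the ring oxygen. A6 is a reductant for A8, so redox exchange and second additions threaten. The enaminone nitrogen can compete with carbon as the nucleophile.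
- Comparison: the chosen route carries the methoxy group from 1, so the ring B oxygen pattern is never in question, and iodine and boron fix both C–C bond sites. The price is a longer linear sequence.

Key step: step 9

Remark on the chemistry: 19 has no stereocentre. C3 of 17 is formed as a racemate and becomes planar again in step 10, so no stereocontrol is planned.

## Route

Step 1
Reactants: 1 isovanillin (3-hydroxy-4-methoxybenzaldehyde)
Product: 3 4-methoxybenzene-1,3-diol, via 3-hydroxy-4-methoxyphenyl formate 2 (not isolated)
Conditions: mCPBA, CH2Cl2, 40 °C; then MeOH, HCl (cat.), 25 °C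
Reagents that add atoms: 3-chloroperbenzoic acid (mCPBA), OOC(=O)c1cccc(Cl)c1
Why: Baeyer–Villiger (Dakin-type) oxidation; in the Criegee adduct the electron-rich aryl group (para-methoxy) migrates in preference to hydride, so the aldehyde becomes formate 2, which acid-catalysed methanolysis cleaves to the phenol.

Step 2
Reactants: 3 4-methoxybenzene-1,3-diol
Product: 4 1-(2,4-dihydroxy-5-methoxyphenyl)ethan-1-one
Conditions: AcOH, BF3·OEt2, 90 °C; then H2O
Reagents that add atoms: acetic acid, CC(=O)O
Why: Friedel–Crafts C-acetylation of the Nencki type; the position para to one hydroxyl and ortho to the other is the most reactive unhindered site (the carbon between the hydroxyls is crowded, the carbon next to methoxy is meta to both hydroxyls), and the BF2 chelate of the product is cleaved by water.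

Step 3
Reactants: 4 1-(2,4-dihydroxy-5-methoxyphenyl)ethan-1-one; 5 3-chloro-3-methylbut-1-yne
Product: 6 1-{2-hydroxy-5-methoxy-4-[(2-methylbut-3-yn-2-yl)oxy]phenyl}ethan-1-one
Conditions: K2CO3, KI, CuI (cat.), acetone, 60 °C
Reagents that add atoms: none
Why: Copper-assisted Williamson-type O-alkylation of a phenol with a tertiary propargylic chloride; the 2-hydroxyl is held in a hydrogen bond to the acetyl oxygen and is the less acidic one, so the 4-hydroxyl should be alkylated.

Step 4
Reactants: 6 1-{2-hydroxy-5-methoxy-4-[(2-methylbut-3-yn-2-yl)oxy]phenyl}ethan-1-one
Product: 8 1-(5-hydroxy-8-methoxy-2,2-dimethyl-2H-chromen-6-yl)ethan-1-one, via allenylphenol 7 (not isolated)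
Conditions: PhNEt2, 190 °C
Reagents that add atoms: none
Why: Aryl propargyl ether Claisen rearrangement, tautomerisation to allenylphenol 7, 1,5-hydrogen shift to the ortho-quinone methide and oxa-6π electrocyclisation; the other ortho position carries the methoxy group, so only the carbon between the two oxygens can rearomatise and one chromene regioisomer is expected, with the chelated hydroxyl staying free.

Step 5
Reactants: 8 1-(5-hydroxy-8-methoxy-2,2-dimethyl-2H-chromen-6-yl)ethan-1-one
Product: 9 1-[8-methoxy-5-(methoxymethoxy)-2,2-dimethyl-2H-chromen-6-yl]ethan-1-one
Conditions: NaH, DMF, 0 °C; MOMCl, 0 → 25 °C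
Reagents that add atoms: chloromethyl methyl ether, COCCl
Why: Williamson-type O-alkylation; NaH breaks the hydrogen bond of the chelated phenol, the phenol is far more acidic than the methyl ketone, and the small chloromethyl ether reaches the flanked phenoxide.

Step 6
Reactants: 9 1-[8-methoxy-5-(methoxymethoxy)-2,2-dimethyl-2H-chromen-6-yl]ethan-1-one
Product: 10 1-[8-methoxy-5-(methoxymethoxy)-2,2-dimethyl-2H-chromen-6-yl]ethenyl trifluoromethanesulfonate
Conditions: KN(SiMe3)2, THF, −78 °C; PhNTf2, −78 → 0 °C
Reagents that add atoms: N-phenylbis(trifluoromethanesulfonimide), O=S(=O)(N(c1ccccc1)S(=O)(=O)C(F)(F)F)C(F)(F)F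
Why: Enol triflate formation; the acetyl methyl is the only acidic C–H, and O-sulfonylation of its potassium enolate gives the 1-arylvinyl triflate.

Step 7
Reactants: 10 1-[8-methoxy-5-(methoxymethoxy)-2,2-dimethyl-2H-chromen-6-yl]ethenyl trifluoromethanesulfonate
Product: 11 2-{1-[8-methoxy-5-(methoxymethoxy)-2,2-dimethyl-2H-chromen-6-yl]ethenyl}-4,4,5,5-tetramethyl-1,3,2-dioxaborolane
Conditions: B2pin2, PdCl2(PPh3)2 (3 mol %), PPh3 (6 mol %), KOPh, toluene, 50 °C
Reagents that add atoms: bis(pinacolato)diboron, CC1(C)OB(OC1(C)C)B1OC(C)(C)C(C)(C)O1
Why: Miyaura borylation of an alkenyl triflate; zerovalent palladium inserts into the C–OTf bond, phenoxide-assisted transmetalation with the diboron and reductive elimination follow, and the weak base KOPh keeps the product from coupling with unreacted triflate.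

Step 8
Reactants: 12 4-iodobenzene-1,3-diol (4-iodoresorcinol)
Product: 13 4-iodo-1,3-phenylene diacetate
Conditions: Ac2O, pyridine, DMAP (cat.), CH2Cl2, 0 → 25 °C
Reagents that add atoms: acetic anhydride, CC(=O)OC(C)=O
Why: DMAP-catalysed O-acetylation of both phenols; the C–I bond is not affected.

Step 9
Reactants: 13 4-iodo-1,3-phenylene diacetate; 14 carbon monoxide; 11 2-{1-[8-methoxy-5-(methoxymethoxy)-2,2-dimethyl-2H-chromen-6-yl]ethenyl}-4,4,5,5-tetramethyl-1,3,2-dioxaborolane
Product: 17 7-hydroxy-3-[8-methoxy-5-(methoxymethoxy)-2,2-dimethyl-2H-chromen-6-yl]chroman-4-one (racemic), via enone diacetate 15 (not isolated), via dihydroxy enone 16 (not isolated)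
Conditions: Pd(OAc)2 (5 mol %), PPh3 (15 mol %), K2CO3 (anhydrous, powdered), anisole, CO (3 bar), 80 °C; then vent, N2, MeOH, K2CO3, 25 °C; aq. NH4Cl
Reagents that add atoms: none
Why: CO and phosphine reduce Pd(OAc)2 to zerovalent palladium, which inserts into the C–I bond of 13; CO insertion gives the aroylpalladium iodide, and carbonate-assisted transmetalation with 11 followed by reductive elimination gives enone 15, forming C4a–C4 and C4–C3. The closest known reaction type is the carbonylative Suzuki–Miyaura coupling of aryl iodides with alkenylboron reagents to aryl vinyl ketones. After venting, methanolic K2CO3 cleaves both aryl acetates to give 16, and the ortho phenoxide adds to the terminal methylene, forming O1–C2. Ring C closes in the 6-endo-trig mode, as in the base-mediated closure of 2'-hydroxy-α-arylacrylophenones to isoflavanones. C3 is protonated without control, so 17 is racemic, which does not matter because step 10 makes C3 planar. Ketone formation should win over direct coupling because the electron-rich aryl–palladium forms the acyl complex quickly, CO is under pressure, and the hindered 1,1-disubstituted boronate transmetalates slowly. Only the ring A ortho oxygen can close, since the 2'-oxygen is a methoxymethyl ether and the para phenoxide cannot reach C2; ring D meets only base.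

Step 10
Reactants: 17 7-hydroxy-3-[8-methoxy-5-(methoxymethoxy)-2,2-dimethyl-2H-chromen-6-yl]chroman-4-one
Product: 18 7-hydroxy-3-[8-methoxy-5-(methoxymethoxy)-2,2-dimethyl-2H-chromen-6-yl]-4H-chromen-4-one
Conditions: DDQ, 1,4-dioxane, 95 °C
Reagents that add atoms: none
Why: Quinone dehydrogenation of an isoflavanone; the enol of 17 gives up hydride from C2 (oxocarbenium stabilised by O1) and then a proton, while ring D has no hydrogen on its quaternary carbon and the 2'-oxygen is masked, so the hydroquinone-type ring B should not be oxidised.

Step 11
Reactants: 18 7-hydroxy-3-[8-methoxy-5-(methoxymethoxy)-2,2-dimethyl-2H-chromen-6-yl]-4H-chromen-4-one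
Product: 19 7-hydroxy-3-(5-hydroxy-8-methoxy-2,2-dimethyl-2H-chromen-6-yl)-4H-chromen-4-one
Conditions: 2 M HCl, MeOH/THF, 40 °C
Reagents that add atoms: none
Why: Acid-catalysed cleavage of the methoxymethyl acetal by transacetalisation to methanol; dilute acid at moderate temperature should free the phenol much faster than it protonates the ring D double bond.

## Compound list

1 | isovanillin (3-hydroxy-4-methoxybenzaldehyde) | COc1ccc(C=O)cc1O | starting material
2 | 3-hydroxy-4-methoxyphenyl formate | COc1ccc(OC=O)cc1O | intermediate (not isolated)
3 | 4-methoxybenzene-1,3-diol | COc1ccc(O)cc1O | intermediate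
4 | 1-(2,4-dihydroxy-5-methoxyphenyl)ethan-1-one | CC(=O)c1cc(OC)c(O)cc1O | intermediate
5 | 3-chloro-3-methylbut-1-yne | CC(C)(Cl)C#C | starting material
6 | 1-{2-hydroxy-5-methoxy-4-[(2-methylbut-3-yn-2-yl)oxy]phenyl}ethan-1-one | CC(=O)c1cc(OC)c(OC(C)(C)C#C)cc1O | intermediate
7 | 1-[2,4-dihydroxy-5-methoxy-3-(3-methylbuta-1,2-dien-1-yl)phenyl]ethan-1-one | CC(=O)c1cc(OC)c(O)c(C=C=C(C)C)c1O | intermediate (not isolated)
8 | 1-(5-hydroxy-8-methoxy-2,2-dimethyl-2H-chromen-6-yl)ethan-1-one | CC(=O)c1cc(OC)c2OC(C)(C)C=Cc2c1O | intermediate
9 | 1-[8-methoxy-5-(methoxymethoxy)-2,2-dimethyl-2H-chromen-6-yl]ethan-1-one | CC(=O)c1cc(OC)c2OC(C)(C)C=Cc2c1OCOC | intermediate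
10 | 1-[8-methoxy-5-(methoxymethoxy)-2,2-dimethyl-2H-chromen-6-yl]ethenyl trifluoromethanesulfonate | C=C(OS(=O)(=O)C(F)(F)F)c1cc(OC)c2OC(C)(C)C=Cc2c1OCOC | intermediate
11 | 2-{1-[8-methoxy-5-(methoxymethoxy)-2,2-dimethyl-2H-chromen-6-yl]ethenyl}-4,4,5,5-tetramethyl-1,3,2-dioxaborolane | C=C(B1OC(C)(C)C(C)(C)O1)c1cc(OC)c2OC(C)(C)C=Cc2c1OCOC | intermediate
12 | 4-iodobenzene-1,3-diol (4-iodoresorcinol) | Oc1ccc(I)c(O)c1 | starting material
13 | 4-iodo-1,3-phenylene diacetate | CC(=O)Oc1ccc(I)c(OC(C)=O)c1 | intermediate
14 | carbon monoxide | [C-]#[O+] | starting material
15 | 4-{2-[8-methoxy-5-(methoxymethoxy)-2,2-dimethyl-2H-chromen-6-yl]prop-2-enoyl}-1,3-phenylene diacetate | C=C(C(=O)c1ccc(OC(C)=O)cc1OC(C)=O)c1cc(OC)c2OC(C)(C)C=Cc2c1OCOC | intermediate (not isolated)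
16 | 1-(2,4-dihydroxyphenyl)-2-[8-methoxy-5-(methoxymethoxy)-2,2-dimethyl-2H-chromen-6-yl]prop-2-en-1-one | C=C(C(=O)c1ccc(O)cc1O)c1cc(OC)c2OC(C)(C)C=Cc2c1OCOC | intermediate (not isolated)
17 | 7-hydroxy-3-[8-methoxy-5-(methoxymethoxy)-2,2-dimethyl-2H-chromen-6-yl]chroman-4-one (racemic) | O=C1c2ccc(O)cc2OCC1c1cc(OC)c2OC(C)(C)C=Cc2c1OCOC | intermediate
18 | 7-hydroxy-3-[8-methoxy-5-(methoxymethoxy)-2,2-dimethyl-2H-chromen-6-yl]-4H-chromen-4-one | O=c1c(-c2cc(OC)c3OC(C)(C)C=Cc3c2OCOC)coc2cc(O)ccc12 | intermediate
19 | 7-hydroxy-3-(5-hydroxy-8-methoxy-2,2-dimethyl-2H-chromen-6-yl)-4H-chromen-4-one | COc1cc(-c2coc3cc(O)ccc3c2=O)c(O)c2c1OC(C)(C)C=C2 | target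

## Step count and risk

Total step count: 11. Longest linear sequence: 10 steps (steps 1 to 7, then 9 to 11); step 8 is a one-step side branch.

**Step 9 (key step).** Three things may go wrong.
- Transmetalation may overtake CO uptake, so that the aryl and vinyl groups couple directly and C4 is missing.
- An acetate may be lost before oxidative addition, after which a phenoxide can capture the aroylpalladium and esters form instead of the ketone.
- In the basic methanol stage, the enolate of 17 may be oxidised by air at C3.

The fallback keeps the three-bond plan but takes carbon monoxide out of the catalytic cycle, and sets out from boronate 11. Commercial 2,4-dihydroxybenzoic acid F1 is acetylated (Ac2O, pyridine) to 2,4-diacetoxybenzoic acid F2. Oxalyl chloride and catalytic DMF in CH2Cl2 convert F2 into 2,4-diacetoxybenzoyl chloride F3. F3 is joined to 11 in an acyl Suzuki–Miyaura coupling of an acid chloride (Pd(PPh3)4, Cs2CO3, anhydrous toluene, 80 °C). This should give enone diacetate 15, where the route is rejoined; K2CO3 in MeOH then leads to 17 as in step 9.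

**Step 7.** The electron-rich 1-arylvinyl triflate 10 may lose triflic acid to give an aryl alkyne, may be hydrolysed back to ketone 9, or may couple with product already formed. The fallback sets out from ketone 9 and avoids the triflate. Condensation with 2,4,6-triisopropylbenzenesulfonyl hydrazide gives N'-{1-[8-methoxy-5-(methoxymethoxy)-2,2-dimethyl-2H-chromen-6-yl]ethylidene}-2,4,6-tri(propan-2-yl)benzenesulfonohydrazide F4. A Shapiro reaction (n-BuLi, 2.2 equiv, THF, −78 → 0 °C) forms the 1-arylvinyllithium, and trapping with 2-isopropoxy-4,4,5,5-tetramethyl-1,3,2-dioxaborolane returns to 11.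

**Step 10.** The quinone may oxidise the free ring A phenol or the electron-rich ring B faster than it dehydrogenates C2–C3, or conversion may stall. The fallback sets out from 17. LiN(SiMe3)2 (2.2 equiv, THF, −78 °C) and then Me3SiCl give trimethyl({3-[8-methoxy-5-(methoxymethoxy)-2,2-dimethyl-2H-chromen-6-yl]-7-[(trimethylsilyl)oxy]-2H-chromen-4-yl}oxy)silane F5. Saegusa–Ito oxidation with Pd(OAc)2 in MeCN follows: a divalent palladium enolate forms at C3 and β-hydride elimination takes a hydrogen from C2. The aqueous work-up also cleaves the aryl silyl ether, and the route is rejoined at 18.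

**Step 3.** The tertiary chloride may lose HCl to the enyne faster than it alkylates the hindered phenoxide next to the methoxy group, leaving 4 unchanged. The fallback sets out from 4 and reaches 8 directly, bypassing steps 3 and 4. It uses 3-methylbut-2-enal and ethylenediammonium diacetate (cat.) in toluene at 110 °C: Knoevenagel-type condensation at the carbon between the two oxygens, then oxa-6π electrocyclisation through the non-chelated 4-oxygen. No compound outside the list is made on this detour (F0).

## Further compounds

F1 | step 9 | 2,4-dihydroxybenzoic acid (purchased) | OC(=O)c1ccc(O)cc1O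
F2 | step 9 | 2,4-diacetoxybenzoic acid | CC(=O)Oc1ccc(C(=O)O)c(OC(C)=O)c1
F3 | step 9 | 2,4-diacetoxybenzoyl chloride | CC(=O)Oc1ccc(C(Cl)=O)c(OC(C)=O)c1
F4 | step 7 | N'-{1-[8-methoxy-5-(methoxymethoxy)-2,2-dimethyl-2H-chromen-6-yl]ethylidene}-2,4,6-tri(propan-2-yl)benzenesulfonohydrazide | CC(=NNS(=O)(=O)c1c(C(C)C)cc(C(C)C)cc1C(C)C)c1cc(OC)c2OC(C)(C)C=Cc2c1OCOC
F5 | step 10 | trimethyl({3-[8-methoxy-5-(methoxymethoxy)-2,2-dimethyl-2H-chromen-6-yl]-7-[(trimethylsilyl)oxy]-2H-chromen-4-yl}oxy)silane | C[Si](C)(C)OC1=C(c2cc(OC)c3OC(C)(C)C=Cc3c2OCOC)COc2cc(O[Si](C)(C)C)ccc12
F0 | step 3 | none | none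
A1 | alternative 1 | 3-[8-methoxy-5-(methoxymethoxy)-2,2-dimethylchroman-6-yl]-7-(methoxymethoxy)-4H-chromen-4-one | COCOc1ccc2c(=O)c(-c3cc(OC)c4OC(C)(C)CCc4c3OCOC)coc2c1
A2 | alternative 1 | 7-(methoxymethoxy)-2,2-dimethyl-4H-1,3-benzodioxin-4-one | COCOc1ccc2C(=O)OC(C)(C)Oc2c1
A3 | alternative 1 | 4-{(E)-2-[8-methoxy-5-(methoxymethoxy)-2,2-dimethylchroman-6-yl]ethenyl}morpholine | COCOc1c(/C=C/N2CCOCC2)cc(OC)c2OC(C)(C)CCc12
A4 | alternative 2 | 7-hydroxy-3-(5-hydroxy-8-methoxy-2,2-dimethylchroman-6-yl)-4H-chromen-4-one | O=c1c(-c2cc(OC)c3OC(C)(C)CCc3c2O)coc2cc(O)ccc12
A5 | alternative 2 | 3-[(3-hydroxyphenoxy)methylidene]benzofuran-2(3H)-one fused to 8-methoxy-2,2-dimethylchroman (lactone oxygen on chroman C5, lactone C3 on chroman C6) | O=C1Oc2c3CCC(C)(C)Oc3c(OC)cc2C1=COc1cccc(O)c1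
A6 | alternative 3 | 3-(5,8-dihydroxy-2,2-dimethyl-2H-chromen-6-yl)-7-(methoxymethoxy)-4H-chromen-4-one | COCOc1ccc2c(=O)c(-c3cc(O)c4OC(C)(C)C=Cc4c3O)coc2c1
A7 | alternative 3 | (E)-3-(dimethylamino)-1-[2-hydroxy-4-(methoxymethoxy)phenyl]prop-2-en-1-one | CN(C)/C=C/C(=O)c1ccc(OCOC)cc1O
A8 | alternative 3 | 2,2-dimethyl-2H-chromene-5,8-dione | CC1(C)C=CC2=C(O1)C(=O)C=CC2=O
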